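While solid monomer is left over, the solution keeps being fed, so after a first climb free monomer should stay between two levels, and those levels bracket the yield. Solid dissolves towards saturation, free monomer slowly turns initiator into living ends, and living ends add free monomer to chains.

solid monomer 0.13 M; initiator 1.4 mol%; time 80 min

    free monomer + living end → monomer in chains + living end, rate k1*[living end]*[free monomer] (k1 = 19.8 L mol⁻¹ min⁻¹)
    solid monomer ⇌ free monomer, rate k2*(cs2 - [free monomer]) while solid is left; crystals form when [free monomer] > cs2 (cs2 = 0.059 M, k2 = 0.0749 min⁻¹)
    initiator + monomer in chains ⇌ idle complex (K3 = 130 L mol⁻¹, k3 = 0.951 L mol⁻¹ min⁻¹)
    free monomer + initiator → living end + monomer in chains (k4 = 0.374 L mol⁻¹ min⁻¹)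

* amount of monomer in chains and idle complex together at 80 min, in percent of the solid monomer charged
* concentration of free monomer in solution at 40 min, in percent of saturation
* the change that raises the amount of monomer in chains and idle complex together at 80 min, in percent of the solid monomer charged most ("none" if none brings more than 2 percentage points) (epsilon / beta / eta / none)
* amount of monomer in chains and idle complex together at 80 min, in percent of the solid monomer charged, after eta

- epsilon: doubling the dissolution coefficient of step 2, all else as stated
- beta: doubling the amount of initiator, all else as stated
- eta: doubling the solubility in step 2, all else as stated

We reckon the yield by hand, assuming the solid lasts.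

1. Living ends cannot exceed the initiator charged, 0.00182 M. At saturation, the step from initiator to living end uses up initiator with a time constant of 45.3 min. We set aside the binding of initiator to chains in this reckoning, so both ends of the bracket are estimates, not strict bounds.

2. Ceiling: hold free monomer at saturation from the first minute. Over 80 min the living ends then work like a full charge for 42.4 min, the run less the time constant times the share of initiator spent. Multiplying k1, saturation, full charge and those minutes gives 69.4 %.

3. Dissolving brings k2 × (saturation − free monomer), and chains take at most k1 × full charge × free monomer. These balance at the floor share, the fraction of saturation where dissolving just feeds chains grown from every bit of initiator: 67.5 %, a quasi-steady state.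

4. Bottom: hold free monomer at the floor share, starting only after 13.4 min of dissolving. This gives 26.9 %.

5. Tightened: halfway between floor and saturation, with the same delay, we commit to 38.8 %.

The forecast gave 38 %, inside our bracket, with 84 % of saturation, eta as the best change and 74 % after it, holding that “dissolution only slightly outruns propagation”.

The flask gives 39.1 %, 83.6 % of saturation at 40 min, best change eta (gain 35 percentage points, against 24 points for beta and 9.5 points for epsilon) and 74.2 % after it.

In this flask free monomer is made 2.71 times as fast as it is used at 21.9 min, but by 80.0 min making over using has come down to 0.952. Free monomer then stands at 78.2 % of saturation, above the floor share of 67.5 %, with solid monomer at 25.4 %. A second flask, charged with 0.052 M of solid monomer at the same loading, has a floor share of 83.9 %, but its solid monomer is down to 0 % at 80.0 min, and its free monomer reads 56.9 % of saturation.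

The constants used here stand for no real mixture; the run is a simulation.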